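**Retrosynthetic overview**

- Feature: ring A is the six-membered carbocycle C4a–C5–C6–C7–C8–C8a. Its C8 carries a CH bonded to propyl and to CH2CO2H, and the acid carbon lies gamma to the C7 oxygen, so C8/O7 plus the side chain is a ring-opened 4-propyl-3,4-dihydrocoumarin.
- Late disconnections: ester hydrolysis, then the C6–prenyl bond (dearomatising C-alkylation of the aromatic ring, run on the methanolysed lactone so that C6 lies between two free hydroxyls), then the C8–CH and O7–C(=O) bonds by carbene-catalysed annulation of the chromanone with hex-2-ynal.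
- Chromanone precursor: the C6–CH2 bond comes from Negishi coupling of a 6-iodide, whose position is fixed by 5-OH-directed iodination, because direct alkylation with an aldehyde would not reliably distinguish C6 from C8.
- Cyclobutane partner: from 3,3-dimethylcyclobutanecarboxylic acid by dehydrogenation to the cyclobutene ester and asymmetric conjugate isopropenylation.
- Ring order: pyranone ring B is built on phloroglucinol first; the cyclobutane is bought; the lactone ring is closed in the key step and reopened; ring A is dearomatised last.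

Key step: step 12

Remark: the target is drawn and named as its 5-hydroxy-4,7-dioxo tautomer, one of the interconverting enol forms of ring A; the sense of induction of each chiral catalyst named is to be confirmed in a first run, both antipodes (or pseudo-enantiomers) being available.

**Route**

Step 1
Reactants: 1 phloroglucinol; 2 3-methylbut-2-enoic acid
Product: 3 5,7-dihydroxy-2,2-dimethylchroman-4-one
Conditions: P2O5 in MeSO3H (1:10 w/w), 70 °C
Reagents that add atoms: none
Why: Friedel–Crafts acylation of the symmetrical triol followed by intramolecular oxa-Michael closure of the ortho-hydroxy enone is a known one-pot chromanone synthesis, and the symmetry of 1 removes any regiochemical question.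

Step 2
Reactants: 3 5,7-dihydroxy-2,2-dimethylchroman-4-one
Product: 4 5-hydroxy-2,2-dimethyl-7-[(triisopropylsilyl)oxy]chroman-4-one
Conditions: i-Pr3SiCl (1.05 equiv), imidazole, DMF, 0 °C
Reagents that add atoms: triisopropylsilyl chloride, CC(C)[Si](Cl)(C(C)C)C(C)C
Why: Selective O-silylation should cap only O7, because the 7-OH is the acidic, unchelated phenol whereas the 5-OH is locked in a hydrogen bond to the C4 ketone.

Step 3
Reactants: 4 5-hydroxy-2,2-dimethyl-7-[(triisopropylsilyl)oxy]chroman-4-one
Product: 5 5-hydroxy-6-iodo-2,2-dimethyl-7-[(triisopropylsilyl)oxy]chroman-4-one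
Conditions: BnMe3N+ ICl2− (1.0 equiv), CaCO3, CH2Cl2/MeOH, rt
Reagents that add atoms: benzyltrimethylammonium dichloroiodate, C[N+](C)(C)Cc1ccccc1.Cl[I-]Cl
Why: Electrophilic aromatic iodination under weakly basic conditions is known to go ortho to the free, chelated 5-OH of 5-hydroxy-7-alkoxy chromones and flavones (C6, not C8), which fixes the site of the later carbon substituent.

Step 4
Reactants: 6 3,3-dimethylcyclobutane-1-carboxylic acid
Product: 7 benzyl 3,3-dimethylcyclobutane-1-carboxylate
Conditions: BnBr, K2CO3, DMF, rt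
Reagents that add atoms: benzyl bromide, BrCc1ccccc1
Why: Carboxylate O-alkylation (SN2) should give a non-volatile, UV-active ester suited to enolate chemistry.

Step 5
Reactants: 7 benzyl 3,3-dimethylcyclobutane-1-carboxylate
Product: 10 benzyl 3,3-dimethylcyclobut-1-ene-1-carboxylate, via α-phenylselanyl ester 8 (not isolated), via selenoxide 9 (not isolated)
Conditions: LiN(i-Pr)2, THF, −78 °C; PhSeBr; then H2O2 (30% aq.), pyridine, 0 °C to rt
Reagents that add atoms: none
Why: α-Selenenylation of the ester enolate followed by oxidation and syn-elimination (selenoxide elimination) should introduce the C1=C2 double bond, and since both β-methylene groups are equivalent only one cyclobutene can form.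

Step 6
Reactants: 10 benzyl 3,3-dimethylcyclobut-1-ene-1-carboxylate
Product: 11 benzyl (1R,2R)-3,3-dimethyl-2-(prop-1-en-2-yl)cyclobutane-1-carboxylate
Conditions: isopropenyl-B(pin) (2 equiv), [RhCl(C2H4)2]2 (2.5 mol%), 2,5-diphenylbicyclo[2.2.2]octa-2,5-diene (5.5 mol%, enantiomer chosen for the configuration of 11), KOH (0.3 equiv), dioxane/H2O 10:1, 50 °C
Reagents that add atoms: isopropenylboronic acid pinacol ester, C=C(C)B1OC(C)(C)C(C)(C)O1
Why: Rhodium-catalysed asymmetric conjugate addition of an alkenylboron reagent (Hayashi–Miyaura reaction), an established reaction of unsaturated esters that ring strain extends to the trisubstituted cyclobutene, should set C2 by syn-carborhodation on the face chosen by the chiral diene, while protonation of the rhodium enolate and base equilibration of the epimerisable C1 give the trans ester.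

Step 7
Reactants: 11 benzyl (1R,2R)-3,3-dimethyl-2-(prop-1-en-2-yl)cyclobutane-1-carboxylate
Product: 12 [(1R,2R)-3,3-dimethyl-2-(prop-1-en-2-yl)cyclobutyl]methanol
Conditions: LiAlH4, THF, 0 °C
Reagents that add atoms: none
Why: Hydride reduction of the ester should give the primary alcohol without touching either ring stereocentre, and C1 is no longer epimerisable afterwards.

Step 8
Reactants: 12 [(1R,2R)-3,3-dimethyl-2-(prop-1-en-2-yl)cyclobutyl]methanol
Product: 13 [(1R,2R)-3,3-dimethyl-2-(prop-1-en-2-yl)cyclobutyl]methyl iodide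
Conditions: I2, PPh3, imidazole, CH2Cl2, 0 °C to rt
Reagents that add atoms: iodine, II
Why: Appel-type iodination displaces the activated primary hydroxyl at the exocyclic CH2 by SN2 under neutral conditions, so the ring stereocentres and the acid-sensitive isopropenylcyclobutane should be untouched.

Step 9
Reactants: 13 [(1R,2R)-3,3-dimethyl-2-(prop-1-en-2-yl)cyclobutyl]methyl iodide; 5 5-hydroxy-6-iodo-2,2-dimethyl-7-[(triisopropylsilyl)oxy]chroman-4-one
Product: 15 6-{[(1S,2R)-3,3-dimethyl-2-(prop-1-en-2-yl)cyclobutyl]methyl}-5-hydroxy-2,2-dimethyl-7-[(triisopropylsilyl)oxy]chroman-4-one, via alkylzinc iodide 14 (not isolated)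
Conditions: 13, Zn dust, LiCl, THF, 40 °C; then 5, Pd(OAc)2 (2 mol%), SPhos (4 mol%), THF, rt, zinc reagent (1.5 equiv) added slowly
Reagents that add atoms: none
Why: Zinc insertion into the primary iodide followed by Negishi cross-coupling should form the C6–CH2 bond exactly at the iodinated carbon, since alkylzinc halides tolerate the ketone and, under Pd/SPhos catalysis with slow addition, the chelated phenol, and the metal sits on the exocyclic CH2 so neither ring stereocentre is affected (the C1 descriptor changes from R to S only through priorities).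

Step 10
Reactants: 15 6-{[(1S,2R)-3,3-dimethyl-2-(prop-1-en-2-yl)cyclobutyl]methyl}-5-hydroxy-2,2-dimethyl-7-[(triisopropylsilyl)oxy]chroman-4-one
Product: 16 6-{[(1S,2R)-3,3-dimethyl-2-(prop-1-en-2-yl)cyclobutyl]methyl}-5,7-dihydroxy-2,2-dimethylchroman-4-one
Conditions: Bu4NF, AcOH (1:1), THF, 0 °C
Reagents that add atoms: none
Why: Fluoride cleavage of the aryl silyl ether, buffered with acetic acid, should free the 7-OH without exposing the chromanone to base.

Step 11
Reactants: 17 hex-2-yn-1-ol
Product: 18 hex-2-ynal
Conditions: Dess–Martin periodinane, CH2Cl2, 0 °C to rt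
Reagents that add atoms: none
Why: Dess–Martin oxidation of the propargylic alcohol should stop at the ynal, which is volatile and is used as a filtered solution.

Step 12
Reactants: 16 6-{[(1S,2R)-3,3-dimethyl-2-(prop-1-en-2-yl)cyclobutyl]methyl}-5,7-dihydroxy-2,2-dimethylchroman-4-one; 18 hex-2-ynal
Product: 19 (10R)-6-{[(1S,2R)-3,3-dimethyl-2-(prop-1-en-2-yl)cyclobutyl]methyl}-5-hydroxy-2,2-dimethyl-10-propyl-2,3,9,10-tetrahydro-4H,8H-pyrano[2,3-f]chromene-4,8-dione
Conditions: 18 (1.5 equiv), (5aS,10bR)-2-mesityl-5a,10b-dihydro-4H,6H-indeno[2,1-b][1,2,4]triazolo[4,3-d][1,4]oxazin-2-ium chloride (10 mol%), toluene, 40 °C, no added base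
Reagents that add atoms: none
Why: The carbene adds to the aldehyde of 18 and the resulting propargylic Breslow intermediate is protonated at the γ-carbon (internal redox) to give an (E)-hex-2-enoyl azolium. The O7/C8 enol unit of 16 engages this species by addition at oxygen and [3,3]-shift, or by direct conjugate addition, so that C8 bonds to the β-carbon; the closest known reaction type is the carbene-catalysed annulation of ynals with naphthols and enolisable 1,3-dicarbonyls to dihydrocoumarins and dihydropyranones. The saturated acyl azolium so formed is captured by the 7-OH in a 6-exo-trig lactonisation, which closes the lactone ring and releases the carbene. The new stereocentre (10R, the propyl-bearing carbon) is controlled by the aminoindanol-derived triazolylidene, whose indane face blocks one face of the acyl azolium. Site selectivity comes from the substrate: C8 is the only unsubstituted ring carbon and only the 7-OH adjoins it, whereas the chelated 5-OH flanks the substituted C6 and cannot lead to a rearomatised product. The step is redox-neutral and needs no oxidant or strong base, so the isopropenyl group and the chromanone should survive.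

Step 13
Reactants: 19 (10R)-6-{[(1S,2R)-3,3-dimethyl-2-(prop-1-en-2-yl)cyclobutyl]methyl}-5-hydroxy-2,2-dimethyl-10-propyl-2,3,9,10-tetrahydro-4H,8H-pyrano[2,3-f]chromene-4,8-dione
Product: 20 methyl (3R)-3-[6-{[(1S,2R)-3,3-dimethyl-2-(prop-1-en-2-yl)cyclobutyl]methyl}-5,7-dihydroxy-2,2-dimethyl-4-oxo-3,4-dihydro-2H-chromen-8-yl]hexanoate
Conditions: NaOMe (1.5 equiv), MeOH/THF, 0 °C; AcOH quench; used without delay
Reagents that add atoms: methanol, CO
Why: Transesterification of the aryl lactone, in which methoxide attacks the activated aryl ester and the stabilised 7-phenoxide leaves, should give the methyl ester and a C6 now flanked by two free hydroxyls, while the benzylic stereocentre is not acidic and stays intact.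

Step 14
Reactants: 20 methyl (3R)-3-[6-{[(1S,2R)-3,3-dimethyl-2-(prop-1-en-2-yl)cyclobutyl]methyl}-5,7-dihydroxy-2,2-dimethyl-4-oxo-3,4-dihydro-2H-chromen-8-yl]hexanoate
Product: 21 methyl (3R)-3-[(6R)-6-{[(1S,2R)-3,3-dimethyl-2-(prop-1-en-2-yl)cyclobutyl]methyl}-5-hydroxy-2,2-dimethyl-6-(3-methylbut-2-en-1-yl)-4,7-dioxo-3,4,6,7-tetrahydro-2H-chromen-8-yl]hexanoate
Conditions: prenyl bromide (1.2 equiv), O-allyl-N-(9-anthracenylmethyl)cinchonidinium bromide (10 mol%), CsOH·H2O (2.5 equiv), toluene/CH2Cl2 7:3, −40 °C
Reagents that add atoms: prenyl bromide (1-bromo-3-methylbut-2-ene), CC(C)=CCBr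
Why: Proposed new method: alkylative dearomatisation with an allylic bromide under chiral ion-pair (phase-transfer) control; the 7-phenoxide of 20 is the anion of an acylphloroglucinol-type ring whose carbon between two oxygens (C6) is a soft, enolate-like nucleophile that should attack the allylic bromide by SN2 and give the non-aromatic vinylogous acid, while the cinchonidinium cation paired with the delocalised O7/O5/O4 anion in a non-polar medium should shield one ring face and set the quaternary centre (6R), the existing stereocentres being too remote to bias the faces; the closest known reaction types are the base-mediated C-prenylation of acylphloroglucinols to lupulone-type triketones and the chiral phase-transfer-catalysed alkylative dearomatisation of acylphloroglucinols with Michael acceptors.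

Step 15
Reactants: 21 methyl (3R)-3-[(6R)-6-{[(1S,2R)-3,3-dimethyl-2-(prop-1-en-2-yl)cyclobutyl]methyl}-5-hydroxy-2,2-dimethyl-6-(3-methylbut-2-en-1-yl)-4,7-dioxo-3,4,6,7-tetrahydro-2H-chromen-8-yl]hexanoate
Product: 22 (3R)-3-[(6R)-6-{[(1S,2R)-3,3-dimethyl-2-(prop-1-en-2-yl)cyclobutyl]methyl}-5-hydroxy-2,2-dimethyl-6-(3-methylbut-2-en-1-yl)-4,7-dioxo-3,4,6,7-tetrahydro-2H-chromen-8-yl]hexanoic acid (target CNP0358381.1)
Conditions: LiOH, THF/H2O 3:1, 0 °C to rt; then 1 M HCl to pH 3 at 0 °C
Reagents that add atoms: lithium hydroxide, [Li+].[OH-]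
Why: Saponification of the methyl ester should proceed while ring A is held as its delocalised vinylogous-acid anion, which disfavours enolisation at C3 and hence retro-oxa-Michael opening of the pyranone, and neither the quaternary nor the benzylic stereocentre is epimerisable.

**Compound list**

1 | phloroglucinol (benzene-1,3,5-triol) | Oc1cc(O)cc(O)c1 | starting material
2 | 3-methylbut-2-enoic acid | CC(C)=CC(=O)O | starting material
3 | 5,7-dihydroxy-2,2-dimethylchroman-4-one | CC1(C)CC(=O)c2c(O)cc(O)cc2O1 | intermediate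
4 | 5-hydroxy-2,2-dimethyl-7-[(triisopropylsilyl)oxy]chroman-4-one | CC1(C)CC(=O)c2c(O)cc(O[Si](C(C)C)(C(C)C)C(C)C)cc2O1 | intermediate
5 | 5-hydroxy-6-iodo-2,2-dimethyl-7-[(triisopropylsilyl)oxy]chroman-4-one | CC1(C)CC(=O)c2c(O)c(I)c(O[Si](C(C)C)(C(C)C)C(C)C)cc2O1 | intermediate
6 | 3,3-dimethylcyclobutane-1-carboxylic acid | CC1(C)CC(C(=O)O)C1 | starting material
7 | benzyl 3,3-dimethylcyclobutane-1-carboxylate | CC1(C)CC(C(=O)OCc2ccccc2)C1 | intermediate
8 | benzyl 3,3-dimethyl-1-(phenylselanyl)cyclobutane-1-carboxylate | CC1(C)CC([Se]c2ccccc2)(C(=O)OCc2ccccc2)C1 | intermediate (not isolated)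
9 | benzyl 3,3-dimethyl-1-(phenylseleninyl)cyclobutane-1-carboxylate (selenoxide) | CC1(C)CC([Se](=O)c2ccccc2)(C(=O)OCc2ccccc2)C1 | intermediate (not isolated)
10 | benzyl 3,3-dimethylcyclobut-1-ene-1-carboxylate | CC1(C)CC(C(=O)OCc2ccccc2)=C1 | intermediate
11 | benzyl (1R,2R)-3,3-dimethyl-2-(prop-1-en-2-yl)cyclobutane-1-carboxylate (trans) | C=C(C)[C@H]1[C@H](C(=O)OCc2ccccc2)CC1(C)C | intermediate
12 | [(1R,2R)-3,3-dimethyl-2-(prop-1-en-2-yl)cyclobutyl]methanol | C=C(C)[C@H]1[C@H](CO)CC1(C)C | intermediate
13 | [(1R,2R)-3,3-dimethyl-2-(prop-1-en-2-yl)cyclobutyl]methyl iodide | C=C(C)[C@H]1[C@H](CI)CC1(C)C | intermediate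
14 | {[(1R,2R)-3,3-dimethyl-2-(prop-1-en-2-yl)cyclobutyl]methyl}zinc iodide | C=C(C)[C@H]1[C@H](C[Zn]I)CC1(C)C | intermediate (not isolated)
15 | 6-{[(1S,2R)-3,3-dimethyl-2-(prop-1-en-2-yl)cyclobutyl]methyl}-5-hydroxy-2,2-dimethyl-7-[(triisopropylsilyl)oxy]chroman-4-one | C=C(C)[C@H]1[C@H](Cc2c(O[Si](C(C)C)(C(C)C)C(C)C)cc3OC(C)(C)CC(=O)c3c2O)CC1(C)C | intermediate
16 | 6-{[(1S,2R)-3,3-dimethyl-2-(prop-1-en-2-yl)cyclobutyl]methyl}-5,7-dihydroxy-2,2-dimethylchroman-4-one (key-step precursor) | C=C(C)[C@H]1[C@H](Cc2c(O)cc3OC(C)(C)CC(=O)c3c2O)CC1(C)C | intermediate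
17 | hex-2-yn-1-ol | CCCC#CCO | starting material
18 | hex-2-ynal | CCCC#CC=O | intermediate
19 | (10R)-6-{[(1S,2R)-3,3-dimethyl-2-(prop-1-en-2-yl)cyclobutyl]methyl}-5-hydroxy-2,2-dimethyl-10-propyl-2,3,9,10-tetrahydro-4H,8H-pyrano[2,3-f]chromene-4,8-dione (chromanone with the dihydrocoumarin lactone fused across O7/C8; key-step product) | C=C(C)[C@H]1[C@H](Cc2c(O)c3C(=O)CC(C)(C)Oc3c3[C@H](CCC)CC(=O)Oc23)CC1(C)C | intermediate
20 | methyl (3R)-3-[6-{[(1S,2R)-3,3-dimethyl-2-(prop-1-en-2-yl)cyclobutyl]methyl}-5,7-dihydroxy-2,2-dimethyl-4-oxo-3,4-dihydro-2H-chromen-8-yl]hexanoate | C=C(C)[C@H]1[C@H](Cc2c(O)c([C@H](CCC)CC(=O)OC)c3OC(C)(C)CC(=O)c3c2O)CC1(C)C | intermediate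
21 | methyl (3R)-3-[(6R)-6-{[(1S,2R)-3,3-dimethyl-2-(prop-1-en-2-yl)cyclobutyl]methyl}-5-hydroxy-2,2-dimethyl-6-(3-methylbut-2-en-1-yl)-4,7-dioxo-3,4,6,7-tetrahydro-2H-chromen-8-yl]hexanoate | C=C(C)[C@H]1[C@H](C[C@]2(CC=C(C)C)C(=O)C([C@H](CCC)CC(=O)OC)=C3OC(C)(C)CC(=O)C3=C2O)CC1(C)C | intermediate
22 | (3R)-3-[(6R)-6-{[(1S,2R)-3,3-dimethyl-2-(prop-1-en-2-yl)cyclobutyl]methyl}-5-hydroxy-2,2-dimethyl-6-(3-methylbut-2-en-1-yl)-4,7-dioxo-3,4,6,7-tetrahydro-2H-chromen-8-yl]hexanoic acid | C=C(C)[C@H]1[C@H](C[C@]2(CC=C(C)C)C(=O)C([C@H](CCC)CC(=O)O)=C3OC(C)(C)CC(=O)C3=C2O)CC1(C)C | target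

**Step count**

Total: 15 steps. Longest linear sequence: 11 steps (steps 4–10 and 12–15, from compound 6).

**Steps most likely to fail, with fallbacks**

Step 14 (the step carrying the label "Proposed new method:") is the riskiest. Alkylation may go to oxygen (O7 or O5) or to C8 instead of C6, and the ion-paired catalyst may discriminate the two ring faces only weakly. The fallback uses known chemistry and gives up catalyst control. It sets out from compound 20, which is treated with NaOMe in MeOH and prenyl bromide at 0 °C, the classical protic conditions for C-prenylation of acylphloroglucinols. This should give 21 together with its C6 epimer, methyl (3R)-3-[(6S)-6-{[(1S,2R)-3,3-dimethyl-2-(prop-1-en-2-yl)cyclobutyl]methyl}-5-hydroxy-2,2-dimethyl-6-(3-methylbut-2-en-1-yl)-4,7-dioxo-3,4,6,7-tetrahydro-2H-chromen-8-yl]hexanoate F1. The two are diastereomers because of the three existing stereocentres and are separated by chromatography. The fallback comes back to the route at compound 21.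

Step 12 is the second risk. The acyl azolium may be transferred to a phenolic oxygen without C–C bond formation, turnover may be slow because the arene is deactivated by the chelated ketone, or facial selectivity may erode. The fallback replaces acyl azolium catalysis by iminium catalysis. It sets out from compound 16, which is combined with commercial (E)-hex-2-enal, α,α-diphenylprolinol trimethylsilyl ether (antipode chosen for the R centre) and benzoic acid in toluene at 0 °C. Friedel–Crafts alkylation at C8 and hemiacetal formation with the 7-OH should give the lactol (10R)-6-{[(1S,2R)-3,3-dimethyl-2-(prop-1-en-2-yl)cyclobutyl]methyl}-5,8-dihydroxy-2,2-dimethyl-10-propyl-2,3,9,10-tetrahydro-4H,8H-pyrano[2,3-f]chromen-4-one F2 as an anomeric mixture. Oxidation of the lactol with Ag2CO3 on Celite in warm toluene then gives the lactone, and the fallback comes back to the route at compound 19.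

Step 6 is the third risk. Carborhodation at the β-carbon next to the quaternary centre may be slower than protodeboronation of the alkenylboronate, and facial control may be incomplete. The fallback uses a covalent auxiliary and a stoichiometric cuprate. It sets out from compound 10:
- Saponification with LiOH in THF/H2O gives 3,3-dimethylcyclobut-1-ene-1-carboxylic acid F3.
- Activation with t-BuCOCl/Et3N and acylation of the lithium salt of (S)-4-benzyl-1,3-oxazolidin-2-one gives (4S)-4-benzyl-3-(3,3-dimethylcyclobut-1-ene-1-carbonyl)-1,3-oxazolidin-2-one F4.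
- Conjugate addition of CH2=C(CH3)MgBr with CuBr·SMe2 in THF/Me2S at −78 to −20 °C, followed by protonation, gives (4S)-4-benzyl-3-[(1R,2R)-3,3-dimethyl-2-(prop-1-en-2-yl)cyclobutane-1-carbonyl]-1,3-oxazolidin-2-one F5. It is freed from its diastereomers by chromatography or crystallisation; the (R)-auxiliary is used instead if it gives the better face selectivity.
- Reductive cleavage with LiBH4 in wet THF gives the alcohol, and the fallback comes back to the route at compound 12.

**Further compounds**

F1 | step 14 | methyl (3R)-3-[(6S)-6-{[(1S,2R)-3,3-dimethyl-2-(prop-1-en-2-yl)cyclobutyl]methyl}-5-hydroxy-2,2-dimethyl-6-(3-methylbut-2-en-1-yl)-4,7-dioxo-3,4,6,7-tetrahydro-2H-chromen-8-yl]hexanoate | C=C(C)[C@H]1[C@H](C[C@@]2(CC=C(C)C)C(=O)C([C@H](CCC)CC(=O)OC)=C3OC(C)(C)CC(=O)C3=C2O)CC1(C)C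
F2 | step 12 | (10R)-6-{[(1S,2R)-3,3-dimethyl-2-(prop-1-en-2-yl)cyclobutyl]methyl}-5,8-dihydroxy-2,2-dimethyl-10-propyl-2,3,9,10-tetrahydro-4H,8H-pyrano[2,3-f]chromen-4-one (lactol, anomeric mixture) | C=C(C)[C@H]1[C@H](Cc2c(O)c3C(=O)CC(C)(C)Oc3c3[C@H](CCC)CC(O)Oc23)CC1(C)C
F3 | step 6 | 3,3-dimethylcyclobut-1-ene-1-carboxylic acid | CC1(C)CC(C(=O)O)=C1
F4 | step 6 | (4S)-4-benzyl-3-(3,3-dimethylcyclobut-1-ene-1-carbonyl)-1,3-oxazolidin-2-one | CC1(C)CC(C(=O)N2C(=O)OC[C@@H]2Cc3ccccc3)=C1
F5 | step 6 | (4S)-4-benzyl-3-[(1R,2R)-3,3-dimethyl-2-(prop-1-en-2-yl)cyclobutane-1-carbonyl]-1,3-oxazolidin-2-one | C=C(C)[C@H]1[C@H](C(=O)N2C(=O)OC[C@@H]2Cc3ccccc3)CC1(C)C
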